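Ring A is the guaiacyl ring on the carbinol carbon C7'', ring B is the aryl ether ring on oxolane C2, and ring C is the guaiacyl ring on oxolane C5. C8'' is the ether-bearing side-chain carbon, and all intermediates keep the oxolane numbers of the target (O1, C2 to C5).
Cuts, in retrosynthetic order: the two O–benzyl bonds, ring A–C7'', C8''–O(ring B), C2–O1 of the oxolane, C2–ring B, C3–CH3 and C4–C5.
Enabling feature: C2 is a benzylic carbon para to the oxygen on ring B. As the CH2 group of a 4-alkyl-2-methoxyphenol it can be oxidised to the exocyclic carbon of a para-quinone methide, and the hydroxyl on C5 next to ring C can reach it through a five-membered transition state.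
Forward order: crotylboration of O-benzylvanillin joins C5–C4. The vinyl group (C3, C2) becomes a butyrolactone that is methylated at C3, and the opened lactone is coupled at C2 with ring B. The oxolane, the only ring built, closes in the key step, then the lactate unit and ring A are attached and both benzyl groups are removed.
Stereochemistry: C5 and C4 come from the reagent-controlled syn-crotylboration, and C3 from alkylation of the lactone enolate anti to the cis methyl and aryl groups. C2 comes from the cyclisation (trans to the C3 methyl), C8'' from ethyl (S)-lactate with Mitsunobu inversion, and C7'' from chelate-controlled Grignard addition.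

Key step: step 11

Step 1
Reactants: 1 4-(benzyloxy)-3-methoxybenzaldehyde
Product: 3 (1S,2R)-1-[4-(benzyloxy)-3-methoxyphenyl]-2-methylbut-3-en-1-ol, via diisopinocampheylborinate 2 (not isolated)
Conditions: cis-2-butene, n-BuLi, KOt-Bu, THF, −78 to −45 °C; (−)-Ipc2BOMe (from (+)-α-pinene), −78 °C; BF3·OEt2; 1, −78 °C; then NaOH, H2O2, rt
Reagents that add atoms: cis-2-butene C/C=C\C
Why: Brown asymmetric crotylboration passes through a closed Zimmerman–Traxler chair, so the Z-crotyl geometry becomes the syn relation of the C5 hydroxyl and the C4 methyl, and the isopinocampheyl groups direct attack to the Si face of the aldehyde, which sets C5 as S and C4 as R.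

Step 2
Reactants: 3 (1S,2R)-1-[4-(benzyloxy)-3-methoxyphenyl]-2-methylbut-3-en-1-ol
Product: 5 (1S,2R)-1-[4-(benzyloxy)-3-methoxyphenyl]-2-methylbutane-1,4-diol, via bis(9-BBN) adduct 4 (not isolated)
Conditions: 9-BBN (2.5 equiv), THF, 0 °C to rt; then NaOH, H2O2, 0 °C
Reagents that add atoms: hydrogen peroxide OO
Why: Anti-Markovnikov hydroboration–oxidation of the monosubstituted alkene puts the new hydroxyl on the terminal carbon C2 without touching a stereocentre, and the extra borane is consumed by the free hydroxyl.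

Step 3
Reactants: 5 (1S,2R)-1-[4-(benzyloxy)-3-methoxyphenyl]-2-methylbutane-1,4-diol
Product: 7 (4R,5S)-5-[4-(benzyloxy)-3-methoxyphenyl]-4-methyloxolan-2-one, via lactol 6 (not isolated)
Conditions: TEMPO (cat.), PhI(OAc)2 (2.2 equiv), CH2Cl2, rt
Reagents that add atoms: none
Why: In this oxoammonium-mediated oxidative lactonisation of a 1,4-diol the primary alcohol reacts much faster than the hindered secondary benzylic one, the hydroxy aldehyde closes to lactol 6, and 6 is oxidised on to the lactone with C4 and C5 unchanged.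

Step 4
Reactants: 7 (4R,5S)-5-[4-(benzyloxy)-3-methoxyphenyl]-4-methyloxolan-2-one
Product: 9 (3R,4R,5S)-5-[4-(benzyloxy)-3-methoxyphenyl]-3,4-dimethyloxolan-2-one, via lithium enolate 8 (not isolated)
Conditions: LiN(SiMe3)2, THF, −78 °C; MeI, −78 to −40 °C
Reagents that add atoms: iodomethane CI
Why: In this lactone enolate alkylation the C4 methyl and the C5 aryl group shield the same face, so MeI enters from the other face and the C3 methyl ends up trans to the C4 methyl; making C3 by C–C bond formation on a ring avoids acyclic hydroboration of a 2-methyl-1-alkene, whose usual anti-Cram 1,2-induction would lead to the cis-dimethyl series.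

Step 5
Reactants: 9 (3R,4R,5S)-5-[4-(benzyloxy)-3-methoxyphenyl]-3,4-dimethyloxolan-2-one
Product: 11 tert-butyldimethylsilyl (2R,3R,4S)-4-[4-(benzyloxy)-3-methoxyphenyl]-4-[(tert-butyldimethylsilyl)oxy]-2,3-dimethylbutanoate, via potassium hydroxy carboxylate 10 (not isolated)
Conditions: KOH, MeOH–H2O, rt, evaporation; TBSCl, imidazole, DMF, rt; used crude
Reagents that add atoms: potassium hydroxide [K+].[OH-]; tert-butyldimethylsilyl chloride CC(C)(C)[Si](C)(C)Cl
Why: In this saponification followed by silylation of the salt, keeping the opened form as its potassium carboxylate prevents relactonisation until both oxygens carry silicon, and no bond to a stereocentre is broken.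

Step 6
Reactants: 11 tert-butyldimethylsilyl (2R,3R,4S)-4-[4-(benzyloxy)-3-methoxyphenyl]-4-[(tert-butyldimethylsilyl)oxy]-2,3-dimethylbutanoate
Product: 12 (2R,3R,4S)-4-[4-(benzyloxy)-3-methoxyphenyl]-4-[(tert-butyldimethylsilyl)oxy]-2,3-dimethylbutan-1-ol
Conditions: i-Bu2AlH (3.5 equiv), CH2Cl2, −78 to 0 °C; aq. potassium sodium tartrate
Reagents that add atoms: none
Why: Hydride reduction of the silyl ester gives the primary alcohol at C2, while the secondary silyl ether and the benzyl ether are inert to the reagent.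

Step 7
Reactants: 12 (2R,3R,4S)-4-[4-(benzyloxy)-3-methoxyphenyl]-4-[(tert-butyldimethylsilyl)oxy]-2,3-dimethylbutan-1-ol
Product: 13 {(1S,2R,3R)-1-[4-(benzyloxy)-3-methoxyphenyl]-4-iodo-2,3-dimethylbutoxy}(tert-butyl)dimethylsilane
Conditions: I2, PPh3, imidazole, CH2Cl2, 0 °C
Reagents that add atoms: iodine II
Why: Appel-type (Garegg–Samuelsson) iodination replaces the primary hydroxyl by SN2 attack on the oxyphosphonium ion under near-neutral conditions that leave the benzylic silyl ether untouched.

Step 8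
Reactants: 14 4-bromo-2-methoxyphenol
Product: 15 (4-bromo-2-methoxyphenoxy)(tert-butyl)dimethylsilane
Conditions: TBSCl, imidazole, DMF, rt
Reagents that add atoms: tert-butyldimethylsilyl chloride CC(C)(C)[Si](C)(C)Cl
Why: Routine silylation of the phenol removes the acidic proton so that the bromide can be turned into a Grignard reagent, and the group later leaves together with the C5 silyl ether.

Step 9
Reactants: 13 {(1S,2R,3R)-1-[4-(benzyloxy)-3-methoxyphenyl]-4-iodo-2,3-dimethylbutoxy}(tert-butyl)dimethylsilane; 15 (4-bromo-2-methoxyphenoxy)(tert-butyl)dimethylsilane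
Product: 17 tert-butyl{4-[(2S,3R,4S)-4-[4-(benzyloxy)-3-methoxyphenyl]-4-[(tert-butyldimethylsilyl)oxy]-2,3-dimethylbutyl]-2-methoxyphenoxy}dimethylsilane, via arylmagnesium bromide 16 (not isolated)
Conditions: 15, Mg, THF, reflux; then 13, Li2CuCl4 (cat.), THF, −20 °C to rt
Reagents that add atoms: none
Why: Copper-catalysed Kochi-type cross-coupling of an aryl Grignard reagent with a primary alkyl iodide forms the C2–ring B bond at a carbon that is not stereogenic, so the neighbouring C3 centre is not at risk.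

Step 10
Reactants: 17 tert-butyl{4-[(2S,3R,4S)-4-[4-(benzyloxy)-3-methoxyphenyl]-4-[(tert-butyldimethylsilyl)oxy]-2,3-dimethylbutyl]-2-methoxyphenoxy}dimethylsilane
Product: 18 (1S,2R,3S)-1-[4-(benzyloxy)-3-methoxyphenyl]-4-(4-hydroxy-3-methoxyphenyl)-2,3-dimethylbutan-1-ol
Conditions: Bu4NF (3 equiv), THF, 0 °C to rt
Reagents that add atoms: none
Why: Fluoride-driven desilylation frees the ring B phenol and the C5 hydroxyl in one operation, while the benzyl ether on ring C stays in place.

Step 11
Reactants: 18 (1S,2R,3S)-1-[4-(benzyloxy)-3-methoxyphenyl]-4-(4-hydroxy-3-methoxyphenyl)-2,3-dimethylbutan-1-ol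
Product: 20 4-{(2R,3R,4R,5S)-5-[4-(benzyloxy)-3-methoxyphenyl]-3,4-dimethyloxolan-2-yl}-2-methoxyphenol, via para-quinone methide 19 (not isolated)
Conditions: Ag2O (2.5 equiv), dry CH2Cl2, high dilution, dark, rt; filtration through Celite
Reagents that add atoms: none
Why: Ag2O removes two electrons and two protons from the only free phenol (the ring B O–H and one benzylic C2–H) and ends as silver metal and water, which gives para-quinone methide 19 with C2 as its electrophilic exocyclic carbon. The C5 hydroxyl then adds to C2 in an intramolecular 1,6-oxa-conjugate addition and ring B regains aromaticity, which forms the C2–O1 bond; the closest known reaction type is oxidative generation of para-quinone methides from 4-alkylphenols with internal capture by an alcohol, as in biomimetic lignan cyclisations. The oxolane closes in a 5-exo-trig mode, since the attacked carbon lies in the new ring and its double-bond partner, the ring B ipso carbon, lies outside it. The one new stereocentre, C2, is controlled by the adjacent C3 centre: 1,3-allylic strain holds the C3–H bond in the plane of the methide, and in the envelope transition state the quinoid ring takes the pseudo-equatorial site away from the C3 methyl, which gives 2R with ring B trans to that methyl. Any 2,3-cis isomer should drain into the more stable trans isomer, because the free para-phenol of 20 lets the C2–O1 bond alone reopen to 19 under mild base, whereas C5 next to the benzyl-protected ring C has no such pathway. The step needs oxidation of ring B only, and capture that is faster than dimerisation or tautomerisation to the styrene, and the benzyl ether on ring C, the high dilution and the five-membered intramolecular capture provide this.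

Step 12
Reactants: 20 4-{(2R,3R,4R,5S)-5-[4-(benzyloxy)-3-methoxyphenyl]-3,4-dimethyloxolan-2-yl}-2-methoxyphenol; 21 ethyl (S)-lactate
Product: 22 ethyl (2R)-2-{4-[(2R,3R,4R,5S)-5-[4-(benzyloxy)-3-methoxyphenyl]-3,4-dimethyloxolan-2-yl]-2-methoxyphenoxy}propanoate
Conditions: PPh3, DIAD, THF, 0 °C to rt
Reagents that add atoms: none
Why: In this Mitsunobu etherification the phenol displaces the oxyphosphonium derivative of the lactate by SN2 with inversion, so the S alcohol becomes the 8''R aryl ether, and ring B can no longer form a quinone methide, which locks C2.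

Step 13
Reactants: 22 ethyl (2R)-2-{4-[(2R,3R,4R,5S)-5-[4-(benzyloxy)-3-methoxyphenyl]-3,4-dimethyloxolan-2-yl]-2-methoxyphenoxy}propanoate
Product: 23 (2R)-2-{4-[(2R,3R,4R,5S)-5-[4-(benzyloxy)-3-methoxyphenyl]-3,4-dimethyloxolan-2-yl]-2-methoxyphenoxy}propanal
Conditions: i-Bu2AlH (1.1 equiv), toluene, −78 °C; MeOH, aq. potassium sodium tartrate; used at once
Reagents that add atoms: none
Why: Partial ester reduction at low temperature stops at the aluminium hemiacetal, which the α-aryloxy oxygen stabilises, and the aldehyde released on work-up is carried on directly so that C8'' has no time to enolise.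

Step 14
Reactants: 14 4-bromo-2-methoxyphenol
Product: 24 1-(benzyloxy)-4-bromo-2-methoxybenzene
Conditions: BnBr, K2CO3, DMF, rt
Reagents that add atoms: benzyl bromide BrCc1ccccc1
Why: Williamson etherification gives ring A the same protecting group as ring C, so both can leave in the last step.

Step 15
Reactants: 23 (2R)-2-{4-[(2R,3R,4R,5S)-5-[4-(benzyloxy)-3-methoxyphenyl]-3,4-dimethyloxolan-2-yl]-2-methoxyphenoxy}propanal; 24 1-(benzyloxy)-4-bromo-2-methoxybenzene
Product: 26 (1R,2R)-1-[4-(benzyloxy)-3-methoxyphenyl]-2-{4-[(2R,3R,4R,5S)-5-[4-(benzyloxy)-3-methoxyphenyl]-3,4-dimethyloxolan-2-yl]-2-methoxyphenoxy}propan-1-ol, via arylmagnesium bromide 25 (not isolated)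
Conditions: 24, Mg, THF, 40 °C; 23, MgBr2·OEt2 (2 equiv), CH2Cl2, −78 °C, then 25 added, −78 °C; aqueous work-up
Reagents that add atoms: none
Why: In this Cram-chelate-controlled Grignard addition magnesium bridges the carbonyl oxygen and the α-aryloxy oxygen, assisted by the ortho-methoxy group, and the aryl nucleophile attacks the face opposite the C8'' methyl, which gives the threo (7''R,8''R) alcohol.

Step 16
Reactants: 26 (1R,2R)-1-[4-(benzyloxy)-3-methoxyphenyl]-2-{4-[(2R,3R,4R,5S)-5-[4-(benzyloxy)-3-methoxyphenyl]-3,4-dimethyloxolan-2-yl]-2-methoxyphenoxy}propan-1-ol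
Product: 27 (1R,2R)-1-(4-hydroxy-3-methoxyphenyl)-2-{4-[(2R,3R,4R,5S)-5-(4-hydroxy-3-methoxyphenyl)-3,4-dimethyloxolan-2-yl]-2-methoxyphenoxy}propan-1-ol
Conditions: H2 (1 atm), 10% Pd/C, EtOAc–MeOH, rt, stopped after two equivalents of H2
Reagents that add atoms: none
Why: Catalytic hydrogenolysis cleaves the two primary benzyl aryl ethers much faster than the secondary benzylic C–O bonds of the oxolane and the carbinol, so all six stereocentres are kept.

Compound list
1 | 4-(benzyloxy)-3-methoxybenzaldehyde (O-benzylvanillin) | COc1cc(C=O)ccc1OCc1ccccc1 | starting material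
2 | diisopinocampheylborinate of 3 (not isolated) | O([C@H](c1ccc(OCc2ccccc2)c(OC)c1)[C@H](C)C=C)B([C@@H]1C[C@@H]2C[C@H]([C@H]1C)C2(C)C)[C@@H]1C[C@@H]2C[C@H]([C@H]1C)C2(C)C | intermediate
3 | (1S,2R)-1-[4-(benzyloxy)-3-methoxyphenyl]-2-methylbut-3-en-1-ol | O[C@H](c1ccc(OCc2ccccc2)c(OC)c1)[C@H](C)C=C | intermediate
4 | bis(9-BBN) adduct of 3, boron on the C5 oxygen and on C2 (not isolated) | B1(O[C@H](c2ccc(OCc3ccccc3)c(OC)c2)[C@H](C)CCB2C3CCCC2CCC3)C2CCCC1CCC2 | intermediate
5 | (1S,2R)-1-[4-(benzyloxy)-3-methoxyphenyl]-2-methylbutane-1,4-diol | O[C@H](c1ccc(OCc2ccccc2)c(OC)c1)[C@H](C)CCO | intermediate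
6 | (4R,5S)-5-[4-(benzyloxy)-3-methoxyphenyl]-4-methyloxolan-2-ol, both anomers (not isolated) | OC1O[C@H](c2ccc(OCc3ccccc3)c(OC)c2)[C@H](C)C1 | intermediate
7 | (4R,5S)-5-[4-(benzyloxy)-3-methoxyphenyl]-4-methyloxolan-2-one | O=C1O[C@H](c2ccc(OCc3ccccc3)c(OC)c2)[C@H](C)C1 | intermediate
8 | lithium enolate of 7 (not isolated) | [Li]OC1=C[C@@H](C)[C@@H](c2ccc(OCc3ccccc3)c(OC)c2)O1 | intermediate
9 | (3R,4R,5S)-5-[4-(benzyloxy)-3-methoxyphenyl]-3,4-dimethyloxolan-2-one | O=C1O[C@H](c2ccc(OCc3ccccc3)c(OC)c2)[C@H](C)[C@H]1C | intermediate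
10 | potassium (2R,3R,4S)-4-[4-(benzyloxy)-3-methoxyphenyl]-4-hydroxy-2,3-dimethylbutanoate (not isolated) | O[C@H](c1ccc(OCc2ccccc2)c(OC)c1)[C@H](C)[C@@H](C)C(=O)[O-].[K+] | intermediate
11 | tert-butyldimethylsilyl (2R,3R,4S)-4-[4-(benzyloxy)-3-methoxyphenyl]-4-[(tert-butyldimethylsilyl)oxy]-2,3-dimethylbutanoate | CC(C)(C)[Si](C)(C)O[C@H](c1ccc(OCc2ccccc2)c(OC)c1)[C@H](C)[C@@H](C)C(=O)O[Si](C)(C)C(C)(C)C | intermediate
12 | (2R,3R,4S)-4-[4-(benzyloxy)-3-methoxyphenyl]-4-[(tert-butyldimethylsilyl)oxy]-2,3-dimethylbutan-1-ol | CC(C)(C)[Si](C)(C)O[C@H](c1ccc(OCc2ccccc2)c(OC)c1)[C@H](C)[C@@H](C)CO | intermediate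
13 | {(1S,2R,3R)-1-[4-(benzyloxy)-3-methoxyphenyl]-4-iodo-2,3-dimethylbutoxy}(tert-butyl)dimethylsilane | CC(C)(C)[Si](C)(C)O[C@H](c1ccc(OCc2ccccc2)c(OC)c1)[C@H](C)[C@@H](C)CI | intermediate
14 | 4-bromo-2-methoxyphenol | COc1cc(Br)ccc1O | starting material
15 | (4-bromo-2-methoxyphenoxy)(tert-butyl)dimethylsilane | COc1cc(Br)ccc1O[Si](C)(C)C(C)(C)C | intermediate
16 | {4-[(tert-butyldimethylsilyl)oxy]-3-methoxyphenyl}magnesium bromide (not isolated) | COc1cc([Mg]Br)ccc1O[Si](C)(C)C(C)(C)C | intermediate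
17 | tert-butyl{4-[(2S,3R,4S)-4-[4-(benzyloxy)-3-methoxyphenyl]-4-[(tert-butyldimethylsilyl)oxy]-2,3-dimethylbutyl]-2-methoxyphenoxy}dimethylsilane | CC(C)(C)[Si](C)(C)O[C@H](c1ccc(OCc2ccccc2)c(OC)c1)[C@H](C)[C@@H](C)Cc1ccc(O[Si](C)(C)C(C)(C)C)c(OC)c1 | intermediate
18 | (1S,2R,3S)-1-[4-(benzyloxy)-3-methoxyphenyl]-4-(4-hydroxy-3-methoxyphenyl)-2,3-dimethylbutan-1-ol | O[C@H](c1ccc(OCc2ccccc2)c(OC)c1)[C@H](C)[C@@H](C)Cc1ccc(O)c(OC)c1 | intermediate
19 | 4-{(2S,3R,4S)-4-[4-(benzyloxy)-3-methoxyphenyl]-4-hydroxy-2,3-dimethylbutylidene}-2-methoxycyclohexa-2,5-dien-1-one (not isolated) | O[C@H](c1ccc(OCc2ccccc2)c(OC)c1)[C@H](C)[C@@H](C)C=C1C=CC(=O)C(OC)=C1 | intermediate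
20 | 4-{(2R,3R,4R,5S)-5-[4-(benzyloxy)-3-methoxyphenyl]-3,4-dimethyloxolan-2-yl}-2-methoxyphenol | COc1cc([C@@H]2O[C@H](c3ccc(OCc4ccccc4)c(OC)c3)[C@H](C)[C@H]2C)ccc1O | intermediate
21 | ethyl (S)-lactate | C[C@H](O)C(=O)OCC | starting material
22 | ethyl (2R)-2-{4-[(2R,3R,4R,5S)-5-[4-(benzyloxy)-3-methoxyphenyl]-3,4-dimethyloxolan-2-yl]-2-methoxyphenoxy}propanoate | CCOC(=O)[C@@H](C)Oc1ccc([C@@H]2O[C@H](c3ccc(OCc4ccccc4)c(OC)c3)[C@H](C)[C@H]2C)cc1OC | intermediate
23 | (2R)-2-{4-[(2R,3R,4R,5S)-5-[4-(benzyloxy)-3-methoxyphenyl]-3,4-dimethyloxolan-2-yl]-2-methoxyphenoxy}propanal | O=C[C@@H](C)Oc1ccc([C@@H]2O[C@H](c3ccc(OCc4ccccc4)c(OC)c3)[C@H](C)[C@H]2C)cc1OC | intermediate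
24 | 1-(benzyloxy)-4-bromo-2-methoxybenzene | COc1cc(Br)ccc1OCc1ccccc1 | intermediate
25 | [4-(benzyloxy)-3-methoxyphenyl]magnesium bromide (not isolated) | COc1cc([Mg]Br)ccc1OCc1ccccc1 | intermediate
26 | (1R,2R)-1-[4-(benzyloxy)-3-methoxyphenyl]-2-{4-[(2R,3R,4R,5S)-5-[4-(benzyloxy)-3-methoxyphenyl]-3,4-dimethyloxolan-2-yl]-2-methoxyphenoxy}propan-1-ol | COc1cc([C@@H](O)[C@@H](C)Oc2ccc([C@@H]3O[C@H](c4ccc(OCc5ccccc5)c(OC)c4)[C@H](C)[C@H]3C)cc2OC)ccc1OCc1ccccc1 | intermediate
27 | (1R,2R)-1-(4-hydroxy-3-methoxyphenyl)-2-{4-[(2R,3R,4R,5S)-5-(4-hydroxy-3-methoxyphenyl)-3,4-dimethyloxolan-2-yl]-2-methoxyphenoxy}propan-1-ol (CNP0171079.2) | COc1cc([C@@H](O)[C@@H](C)Oc2ccc([C@@H]3O[C@H](c4ccc(O)c(OC)c4)[C@H](C)[C@H]3C)cc2OC)ccc1O | target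

Total step count: 16
Longest linear sequence: 14 steps (steps 1–7, 9–13, 15 and 16)

Steps most likely to fail

Step 11. One-electron chemistry at silver may couple phenoxyl radicals at the free ortho position of ring B. The methide may tautomerise to the conjugated styrene, which would erase C3, or capture may be incompletely trans-selective at C2. The fallback reaches the same methide by elimination instead of oxidation; it sets out from 12 and comes back at 20. Alcohol 12 is oxidised with Dess–Martin periodinane to the silyloxy dimethylbutanal F1. Grignard reagent 16 is added to give the epimeric ring B benzylic alcohols F2, and acetylation (Ac2O, pyridine, DMAP) gives the benzylic acetate F3. Bu4NF in THF then removes both silyl groups. The ring B phenoxide expels acetate in a 1,6-elimination to give 19, external adducts of 19 stay reversible in the basic medium, and the freed C5 hydroxyl closes the ring to 20.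

Step 15. An aryloxy oxygen is a weak donor for magnesium, so open Felkin–Anh attack may compete and erode the threo selectivity. The aldehyde may also enolise, with loss of configuration at C8''. The fallback sets C7'' by hydride delivery to a ketone instead of aryl delivery to an aldehyde; it sets out from 22 and comes back at 26. Ester 22 is converted with MeNH(OMe)·HCl and i-PrMgCl into the Weinreb amide F4, and Grignard reagent 25 adds once to give the α-aryloxy aryl ketone F5. Reduction with LiBH(s-Bu)3 in THF at −78 °C uses a bulky non-chelating hydride that follows the polar Felkin–Anh model, attacking anti to the C8''–O bond, and should give the threo alcohol 26.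

Step 9. Substitution at the β-branched primary carbon may be slow, so halogen–metal exchange, elimination or homocoupling of the Grignard reagent may take over. The fallback reverses the polarity of the two partners; it sets out from 13 (with 15) and comes back at 17. Iodide 13 is lithiated with t-BuLi (2 equiv, Et2O, −78 °C) and trapped with B-methoxy-9-BBN to give the lithium alkyl(methoxy)borate F6. F6 is joined to bromide 15 in a B-alkyl Suzuki–Miyaura coupling (Pd(dppf)Cl2, K3PO4, DMF–H2O, rt) to give 17.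

Further compounds
F1 | step 11 | (2R,3R,4S)-4-[4-(benzyloxy)-3-methoxyphenyl]-4-[(tert-butyldimethylsilyl)oxy]-2,3-dimethylbutanal | CC(C)(C)[Si](C)(C)O[C@H](c1ccc(OCc2ccccc2)c(OC)c1)[C@H](C)[C@@H](C)C=O
F2 | step 11 | (2R,3R,4S)-4-[4-(benzyloxy)-3-methoxyphenyl]-4-[(tert-butyldimethylsilyl)oxy]-1-{4-[(tert-butyldimethylsilyl)oxy]-3-methoxyphenyl}-2,3-dimethylbutan-1-ol, both C1 epimers | CC(C)(C)[Si](C)(C)O[C@H](c1ccc(OCc2ccccc2)c(OC)c1)[C@H](C)[C@@H](C)C(O)c1ccc(O[Si](C)(C)C(C)(C)C)c(OC)c1
F3 | step 11 | (2R,3R,4S)-4-[4-(benzyloxy)-3-methoxyphenyl]-4-[(tert-butyldimethylsilyl)oxy]-1-{4-[(tert-butyldimethylsilyl)oxy]-3-methoxyphenyl}-2,3-dimethylbutyl acetate, both C1 epimers | CC(C)(C)[Si](C)(C)O[C@H](c1ccc(OCc2ccccc2)c(OC)c1)[C@H](C)[C@@H](C)C(OC(C)=O)c1ccc(O[Si](C)(C)C(C)(C)C)c(OC)c1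
F4 | step 15 | (2R)-2-{4-[(2R,3R,4R,5S)-5-[4-(benzyloxy)-3-methoxyphenyl]-3,4-dimethyloxolan-2-yl]-2-methoxyphenoxy}-N-methoxy-N-methylpropanamide | CON(C)C(=O)[C@@H](C)Oc1ccc([C@@H]2O[C@H](c3ccc(OCc4ccccc4)c(OC)c3)[C@H](C)[C@H]2C)cc1OC
F5 | step 15 | (2R)-1-[4-(benzyloxy)-3-methoxyphenyl]-2-{4-[(2R,3R,4R,5S)-5-[4-(benzyloxy)-3-methoxyphenyl]-3,4-dimethyloxolan-2-yl]-2-methoxyphenoxy}propan-1-one | COc1cc(C(=O)[C@@H](C)Oc2ccc([C@@H]3O[C@H](c4ccc(OCc5ccccc5)c(OC)c4)[C@H](C)[C@H]3C)cc2OC)ccc1OCc1ccccc1
F6 | step 9 | lithium {(2S,3R,4S)-4-[4-(benzyloxy)-3-methoxyphenyl]-4-[(tert-butyldimethylsilyl)oxy]-2,3-dimethylbutyl}(methoxy)-9-borabicyclo[3.3.1]nonan-9-uide | CC(C)(C)[Si](C)(C)O[C@H](c1ccc(OCc2ccccc2)c(OC)c1)[C@H](C)[C@@H](C)C[B-]1(OC)C2CCCC1CCC2.[Li+]
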